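**Plan**

- Retrosynthesis: cut the vanillate at the C6–O ester bond, the isopropyl group at C4 (ketone plus isopropyl nucleophile) and the C7=C8–CH3 unit back to a C8 ketone. Then cut ring B at C6–C7 and C1–C10, which leaves a cyclopentenyl acylsilane (C6, C5, C1 on ring A) and the lithium enolate of methyl vinyl ketone (C7–C10).
- Enabling feature: in the seven-membered ring B, C6 (oxygen-bearing), C5 and the quaternary C1 sit on or next to the five-membered ring A, and C7–C10 have the pattern of a buta-1,3-dien-2-olate (C8 at carbonyl level, C10 a methylene). Ring B can therefore arise in one (3+4) annulation in which silicon moves from C6 to its oxygen and C1 becomes quaternary by ring expansion of a cis-divinylcyclopropane.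
- Forward: ring A comes from 2-bromo-3-methylcyclopent-2-enone and is armed as the acylsilane; ring B is closed in the annulation and the C9 oxygen is added to the resulting enolate in the same flask. C8 is then methylenated and conjugated, C6 reduced and esterified, and C4 converted to the tertiary carbinol last.
- Stereochemistry: a CBS reduction sets the C4 carbinol, which directs C1 in the annulation (new bond anti to the silyloxy group). The C1 methyl directs C9, C5 is set by protonation, and the C4 hydroxyl delivers hydride to C6. C4 is finally oxidised and re-created by isopropyl addition anti to the C1 methyl.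

Key step: step 5

Remark: bicyclic compounds carry daucane numbering (C1 quaternary ring-fusion carbon with its methyl, C2, C3, C4 carbinol carbon of ring A, C5 ring-fusion CH, C6 ester carbon, C7, C8 methyl-bearing carbon, C9 carbinol, C10; ring A = C1–C5, ring B = C1, C5–C10); β is the face of the C1 methyl, α the opposite face.

**Route**

Step 1
Reactants: 1 2-bromo-3-methylcyclopent-2-en-1-one
Product: 2 (S)-2-bromo-3-methylcyclopent-2-en-1-ol
Conditions: (R)-2-methyl-CBS-oxazaborolidine (10 mol%), BH3·SMe2, THF, −20 °C; MeOH quench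
Reagents that add atoms: none
Why: Corey–Bakshi–Shibata reduction, in which the bromoalkenyl carbon acts as the large group on the oxazaborolidine–borane complex, so that hydride should be delivered to one carbonyl face and set the (S)-carbinol (the later C4).

Step 2
Reactants: 2 (S)-2-bromo-3-methylcyclopent-2-en-1-ol
Product: 3 (S)-[(2-bromo-3-methylcyclopent-2-en-1-yl)oxy]triethylsilane
Conditions: Et3SiCl, imidazole, DMF, 0 °C to rt
Reagents that add atoms: chlorotriethylsilane, CC[Si](Cl)(CC)CC
Why: Standard alcohol silylation; the triethylsilyl ether survives the organolithium steps, serves as the bulky face-blocking group in step 5 and is removable with dilute acid in step 8.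

Step 3
Reactants: 3 (S)-[(2-bromo-3-methylcyclopent-2-en-1-yl)oxy]triethylsilane
Product: 5 (S)-[2-methyl-5-(triethylsilyloxy)cyclopent-1-en-1-yl](morpholin-4-yl)methanone, via alkenyllithium 4 (not isolated)
Conditions: t-BuLi (2.1 equiv), Et2O, −78 °C; morpholine-4-carbonyl chloride, −78 °C to 0 °C
Reagents that add atoms: morpholine-4-carbonyl chloride, O=C(Cl)N1CCOCC1
Why: Bromine–lithium exchange of an alkenyl bromide followed by acylation of the alkenyllithium with a carbamoyl chloride (addition–elimination), which should stop at the amide because the product is a poor electrophile.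

Step 4
Reactants: 5 (S)-[2-methyl-5-(triethylsilyloxy)cyclopent-1-en-1-yl](morpholin-4-yl)methanone
Product: 6 (S)-[dimethyl(phenyl)silyl][2-methyl-5-(triethylsilyloxy)cyclopent-1-en-1-yl]methanone
Conditions: PhMe2SiLi (from PhMe2SiCl and Li, THF, 0 °C), THF, −78 °C; aq NH4Cl
Reagents that add atoms: dimethylphenylsilyllithium, [Li][Si](C)(C)c1ccccc1 (made from chlorodimethyl(phenyl)silane, C[Si](C)(Cl)c1ccccc1)
Why: Acyl substitution of a morpholine amide by a silyllithium is an established route to acylsilanes without over-addition, and the fully substituted β-carbon of the enoyl unit should block conjugate addition.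

Step 5
Reactants: 6 (S)-[dimethyl(phenyl)silyl][2-methyl-5-(triethylsilyloxy)cyclopent-1-en-1-yl]methanone; 7 2-(trimethylsilyloxy)buta-1,3-diene
Product: 11 9α-hydroxy-8-oxo bicyclic silyl enol ether (1β-CH3; 4β-OSiEt3; C5=C6–OSiMe2Ph), via lithium buta-1,3-dien-2-olate 8 (not isolated), via cis-divinylcyclopropanolate 9 (not isolated), via cycloheptadienyl lithium enolate 10 (not isolated)
Conditions: 7, MeLi, THF, 0 °C to rt; −80 °C, add 6, then to −30 °C; −78 °C, 2-(phenylsulfonyl)-3-phenyloxaziridine; AcOH, then aq NH4Cl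
Reagents that add atoms: 2-(phenylsulfonyl)-3-phenyloxaziridine, O=S(=O)(N1OC1c1ccccc1)c1ccccc1
Why: Addition of the enolate carbon of 8 to the acylsilane carbonyl of 6 forms C6–C7 and triggers a 1,2-Brook shift of silicon from carbon to oxygen with closure (3-exo-trig) onto the ketone to give the cis-1,2-divinylcyclopropanolate 9, which ring-expands by an alkoxide-accelerated [3,3]-sigmatropic (oxy-Cope) shift through a boat transition state, breaking C6–C8 and forming C1–C10, to the enolate 10. The closest known reaction type is the Brook rearrangement-mediated [3+4] annulation of β-substituted acryloylsilanes with lithium enolates of alkenyl methyl ketones, which includes cyclic acryloylsilanes that deliver a methyl-bearing quaternary ring-fusion carbon. Ring B is thus closed as a seven-membered carbocycle by a formal (3+4) annulation whose ring-forming event is the six-electron sigmatropic expansion of a three-membered ring. C1 is controlled by the C4 stereocentre: the cyclopropane and then the C1–C10 bond should form on the cyclopentene face that carries the small C4–H (α), away from the triethylsilyloxy group, so the C1 methyl ends β, cis to the C4 oxygen; C9 is controlled by the C1 methyl, because the oxaziridine should transfer oxygen to the α-face of enolate 10, opposite the pseudo-axial methyl, which is also the equatorial and thermodynamically preferred position of an epimerisable α-ketol. The step needs 1,2- over 1,4-addition to the enoyl silane (secured by the fully substituted β-carbon C1), [3+4] over [3+2] annulation (secured by the vinyl group on the enolate) and hydroxylation at C9 only (secured because the sigmatropic shift leaves the enolate double bond at C8=C9 and the C6 oxygen as an unreactive silyl enol ether).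

Step 6
Reactants: 11 9α-hydroxy-8-oxo bicyclic silyl enol ether
Product: 12 9α-(tert-butyldimethylsilyloxy)-8-oxo bicyclic silyl enol ether
Conditions: t-BuMe2SiCl, imidazole, DMF, rt
Reagents that add atoms: tert-butylchlorodimethylsilane, CC(C)(C)[Si](C)(C)Cl
Why: Standard silylation of the only free hydroxyl under imidazole conditions, which should neither enol-silylate the C8 ketone nor cleave the acid-labile silyl enol ether.

Step 7
Reactants: 12 9α-(tert-butyldimethylsilyloxy)-8-oxo bicyclic silyl enol ether
Product: 13 8-methylene bicyclic silyl enol ether (1β-CH3; 4β-OSiEt3; C5=C6–OSiMe2Ph; 9α-OSiMe2t-Bu)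
Conditions: Ph3PCH3Br, KOt-Bu, THF, 0 °C to rt
Reagents that add atoms: methyltriphenylphosphonium bromide, C[P+](c1ccccc1)(c1ccccc1)c1ccccc1.[Br-]
Why: Wittig methylenation of the only carbonyl group, the C6 carbonyl being masked as its silyl enol ether; C9 is α to the ketone but already holds its oxygen in the equatorial, thermodynamically preferred position, so base-induced epimerisation should not change it.

Step 8
Reactants: 13 8-methylene bicyclic silyl enol ether
Product: 15 hydroxy enone (4β-OH; 5α-H; 6-oxo; C7=C8–CH3; 9α-OSiMe2t-Bu), via exo-methylene ketone 14 (not isolated)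
Conditions: aq HCl (1 M), THF, 0 °C to rt
Reagents that add atoms: none
Why: Acid hydrolysis of the silyl enol ether and of the triethylsilyl ether, with C-protonation at C5 on the α-face (opposite the C1 methyl and the C4 oxygen, giving the trans ring fusion, which a C4–OH···O=C6 hydrogen bond also favours at equilibrium), followed by acid-catalysed isomerisation of the β,γ-unsaturated ketone 14 through its dienol into conjugation as C7=C8.

Step 9
Reactants: 15 hydroxy enone
Product: 16 4β,6α-diol (5α-H; C7=C8–CH3; 9α-OSiMe2t-Bu)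
Conditions: Me4NBH(OAc)3, MeCN/AcOH, −30 °C to 0 °C
Reagents that add atoms: none
Why: Evans–Saksena reduction, in which the C4 hydroxyl exchanges onto boron and delivers hydride intramolecularly to the β-face of the C6 carbonyl (1,2-reduction of the enone), which should give the anti-1,3-diol with the 6α-hydroxyl that an external hydride, approaching anti to the axial C1 methyl, would not give.

Step 10
Reactants: 17 vanillic acid (4-hydroxy-3-methoxybenzoic acid)
Product: 19 4-(tert-butyldimethylsilyloxy)-3-methoxybenzoic acid, via silyl ester 18 (not isolated)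
Conditions: t-BuMe2SiCl (2.5 equiv), imidazole, DMF, rt; then AcOH/THF/H2O, rt
Reagents that add atoms: tert-butylchlorodimethylsilane, CC(C)(C)[Si](C)(C)Cl
Why: Exhaustive silylation followed by selective hydrolysis of the labile silyl ester, the aryl silyl ether being stable to aqueous acetic acid.

Step 11
Reactants: 16 4β,6α-diol; 19 4-(tert-butyldimethylsilyloxy)-3-methoxybenzoic acid
Product: 20 6α-[4-(tert-butyldimethylsilyloxy)-3-methoxybenzoyl] ester with free 4β-OH
Conditions: EDC·HCl, DMAP (cat.), CH2Cl2, 0 °C
Reagents that add atoms: none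
Why: Steglich-type carbodiimide esterification; the equatorial allylic C6 hydroxyl should be acylated in preference to the C4 hydroxyl, which is flanked on its own face by the cis C5–C6 bond and the syn C1 methyl.

Step 12
Reactants: 20 6α-aroyl ester with free 4β-OH
Product: 21 4-ketone (6α-aroyl ester; 9α-OSiMe2t-Bu)
Conditions: Dess–Martin periodinane, CH2Cl2, 0 °C to rt
Reagents that add atoms: none
Why: Dess–Martin oxidation of the only free hydroxyl under non-basic conditions, which should leave the β-aroyloxy ketone free of E1cB elimination and of epimerisation at C5.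

Step 13
Reactants: 21 4-ketone
Product: 22 bis(tert-butyldimethylsilyl) ether of the target (4β-OH; 4α-isopropyl)
Conditions: i-PrMgCl, LaCl3·2LiCl, THF, −40 °C to 0 °C
Reagents that add atoms: isopropylmagnesium chloride, CC(C)[Mg]Cl
Why: Lanthanum chloride-promoted Grignard 1,2-addition, which suppresses enolisation and β-hydride reduction; attack on the α-face of the C4 ketone, opposite the C1 methyl and the β-disposed C5–C6 bond, should place the hydroxyl β and the isopropyl group α, and the hindered aryl ester is far less electrophilic than the ketone.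

Step 14
Reactants: 22 bis(tert-butyldimethylsilyl) ether of the target
Product: 23 target, (3R,3aS,4S,7S,8aR)-3,7-dihydroxy-6,8a-dimethyl-3-(propan-2-yl)-1,2,3,3a,4,7,8,8a-octahydroazulen-4-yl 4-hydroxy-3-methoxybenzoate
Conditions: Bu4NF, AcOH (1:1), THF, 0 °C to rt
Reagents that add atoms: none
Why: Fluoride-mediated desilylation of the aryl and the secondary allylic silyl ethers, buffered with acetic acid so that the allylic ester should neither migrate nor be cleaved.

**Compound list**

1 | 2-bromo-3-methylcyclopent-2-en-1-one | CC1=C(Br)C(=O)CC1 | starting material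
2 | (S)-2-bromo-3-methylcyclopent-2-en-1-ol | O[C@H]1CCC(C)=C1Br | intermediate
3 | (S)-[(2-bromo-3-methylcyclopent-2-en-1-yl)oxy]triethylsilane | CC[Si](CC)(CC)O[C@H]1CCC(C)=C1Br | intermediate
4 | (S)-[2-methyl-5-(triethylsilyloxy)cyclopent-1-en-1-yl]lithium | CC[Si](CC)(CC)O[C@H]1CCC(C)=C1[Li] | intermediate
5 | (S)-[2-methyl-5-(triethylsilyloxy)cyclopent-1-en-1-yl](morpholin-4-yl)methanone | CC[Si](CC)(CC)O[C@H]1CCC(C)=C1C(=O)N1CCOCC1 | intermediate
6 | (S)-[dimethyl(phenyl)silyl][2-methyl-5-(triethylsilyloxy)cyclopent-1-en-1-yl]methanone | CC[Si](CC)(CC)O[C@H]1CCC(C)=C1C(=O)[Si](C)(C)c1ccccc1 | intermediate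
7 | 2-(trimethylsilyloxy)buta-1,3-diene | C=CC(=C)O[Si](C)(C)C | starting material
8 | lithium buta-1,3-dien-2-olate | [Li]OC(=C)C=C | intermediate
9 | lithium (1S,2R)-2-[dimethyl(phenyl)silyloxy]-2-[(5S)-2-methyl-5-(triethylsilyloxy)cyclopent-1-en-1-yl]-1-vinylcyclopropan-1-olate (vinyl and cyclopentenyl cis) | [Li]O[C@]1(C=C)C[C@@]1(O[Si](C)(C)c1ccccc1)C1=C(C)CC[C@@H]1O[Si](CC)(CC)CC | intermediate
10 | bicyclic lithium enolate: 1β-CH3, 4β-OSiEt3, C5=C6–OSiMe2Ph, C8(OLi)=C9 | [Li]OC1=CC[C@@]2(C)CC[C@H](O[Si](CC)(CC)CC)C2=C(O[Si](C)(C)c2ccccc2)C1 | intermediate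
11 | bicyclic α-hydroxy ketone: 1β-CH3, 4β-OSiEt3, C5=C6–OSiMe2Ph, 8-oxo, 9α-OH | O=C1[C@@H](O)C[C@@]2(C)CC[C@H](O[Si](CC)(CC)CC)C2=C(O[Si](C)(C)c2ccccc2)C1 | intermediate
12 | as 11 with 9α-OSiMe2t-Bu | O=C1[C@@H](O[Si](C)(C)C(C)(C)C)C[C@@]2(C)CC[C@H](O[Si](CC)(CC)CC)C2=C(O[Si](C)(C)c2ccccc2)C1 | intermediate
13 | 8-methylene compound: 1β-CH3, 4β-OSiEt3, C5=C6–OSiMe2Ph, C8=CH2, 9α-OSiMe2t-Bu | C=C1[C@@H](O[Si](C)(C)C(C)(C)C)C[C@@]2(C)CC[C@H](O[Si](CC)(CC)CC)C2=C(O[Si](C)(C)c2ccccc2)C1 | intermediate
14 | β,γ-unsaturated ketone: 4β-OH, 5α-H, 6-oxo, C8=CH2, 9α-OSiMe2t-Bu | O=C1CC(=C)[C@@H](O[Si](C)(C)C(C)(C)C)C[C@@]2(C)CC[C@H](O)[C@H]12 | intermediate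
15 | hydroxy enone: 4β-OH, 5α-H, 6-oxo, C7=C8–CH3, 9α-OSiMe2t-Bu | O=C1C=C(C)[C@@H](O[Si](C)(C)C(C)(C)C)C[C@@]2(C)CC[C@H](O)[C@H]12 | intermediate
16 | diol: 4β-OH, 5α-H, 6α-OH, C7=C8–CH3, 9α-OSiMe2t-Bu | O[C@H]1C=C(C)[C@@H](O[Si](C)(C)C(C)(C)C)C[C@@]2(C)CC[C@H](O)[C@H]12 | intermediate
17 | vanillic acid | COc1cc(C(=O)O)ccc1O | starting material
18 | tert-butyldimethylsilyl 4-(tert-butyldimethylsilyloxy)-3-methoxybenzoate | COc1cc(C(=O)O[Si](C)(C)C(C)(C)C)ccc1O[Si](C)(C)C(C)(C)C | intermediate
19 | 4-(tert-butyldimethylsilyloxy)-3-methoxybenzoic acid | COc1cc(C(=O)O)ccc1O[Si](C)(C)C(C)(C)C | intermediate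
20 | 6α-aroyl ester: 4β-OH, 5α-H, 9α-OSiMe2t-Bu, aryl O-silylated | COc1cc(C(=O)O[C@H]2C=C(C)[C@@H](O[Si](C)(C)C(C)(C)C)C[C@@]3(C)CC[C@H](O)[C@H]23)ccc1O[Si](C)(C)C(C)(C)C | intermediate
21 | 4-ketone of 20 | COc1cc(C(=O)O[C@H]2C=C(C)[C@@H](O[Si](C)(C)C(C)(C)C)C[C@@]3(C)CCC(=O)[C@H]23)ccc1O[Si](C)(C)C(C)(C)C | intermediate
22 | bis(tert-butyldimethylsilyl) ether of the target: 4β-OH, 4α-isopropyl | COc1cc(C(=O)O[C@H]2C=C(C)[C@@H](O[Si](C)(C)C(C)(C)C)C[C@@]3(C)CC[C@@](O)(C(C)C)[C@H]23)ccc1O[Si](C)(C)C(C)(C)C | intermediate
23 | (3R,3aS,4S,7S,8aR)-3,7-dihydroxy-6,8a-dimethyl-3-(propan-2-yl)-1,2,3,3a,4,7,8,8a-octahydroazulen-4-yl 4-hydroxy-3-methoxybenzoate | COc1cc(C(=O)O[C@H]2C=C(C)[C@@H](O)C[C@@]3(C)CC[C@@](O)(C(C)C)[C@H]23)ccc1O | target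

**Step count and risks**

Total step count: 14. Longest linear sequence: 13 steps (steps 1–9 and 11–14; step 10 is a one-step side branch).

Steps most likely to fail:

1. Step 5. The ring expansion must form a bond at a fully substituted alkene carbon that carries a cis methyl group. If this sigmatropic step is slower than reopening of the cyclopropanolate on warming, the cascade stalls or fragments before the enolate can be hydroxylated. Fallback: a neutral, stepwise version that sets out from cyclopropanolate 9 (made from 6 and 8 at −80 °C as in step 5) and returns to the route at enolate 10. Compound 9 is silylated cold with Me3SiCl to the bis(silyl ether) of the cis-divinylcyclopropanediol F1, which is isolated and heated in toluene (80–110 °C) so that the neutral divinylcyclopropane–cycloheptadiene rearrangement gives the bis(silyl enol ether) F2. MeLi (THF, 0 °C) then cleaves the less hindered trimethylsilyl enol ether and regenerates enolate 10, which is hydroxylated as in step 5 to give 11.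

2. Step 11. Site selectivity may be lost through competing acylation of the C4 hydroxyl, double acylation, or a base-mediated 1,3-acyl shift between the two oxygens. Fallback: the tertiary carbinol is built before any ester exists, setting out from 13 and returning at 22.
   - MeLi then i-Pr3SiOTf exchanges the labile silyl enol ether of 13 for the robust triisopropylsilyl enol ether F3.
   - PPTS in MeOH removes only the triethylsilyl group to give the 4β-alcohol F4.
   - Dess–Martin periodinane gives the β-silyloxy enone F5.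
   - i-PrMgCl with LaCl3·2LiCl adds to the C4 carbonyl from the α-face to give the tertiary carbinol F6.
   - Bu4NF/AcOH at −20 °C, then a trace of Et3N, unmasks and conjugates the ketone to the hydroxy enone F7.
   - Me4NBH(OAc)3 reduces C6 under direction of the tertiary hydroxyl to the diol F8, whose only acylable hydroxyl is esterified with 19 (EDC·HCl, DMAP) to give 22.

3. Step 13. The Grignard reagent may transfer a β-hydride (reducing the ketone back to the alcohol) or deprotonate C5, which expels the C6 aroyloxy group (E1cB). Fallback: from 21, 2-propenylmagnesium bromide with LaCl3·2LiCl (an sp2 nucleophile with no transferable β-hydride and lower basicity) gives the isopropenyl carbinol F9. Chemoselective hydrogenation of the 1,1-disubstituted alkene (H2, RhCl(PPh3)3, benzene, rt), which should leave the trisubstituted ring alkene untouched, returns the route at 22.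

**Further compounds**

F1 | step 5 | (1S,2R)-2-[dimethyl(phenyl)silyloxy]-2-[(5S)-2-methyl-5-(triethylsilyloxy)cyclopent-1-en-1-yl]-1-(trimethylsilyloxy)-1-vinylcyclopropane | C[Si](C)(C)O[C@]1(C=C)C[C@@]1(O[Si](C)(C)c1ccccc1)C1=C(C)CC[C@@H]1O[Si](CC)(CC)CC
F2 | step 5 | bicyclic bis(silyl enol ether): 1β-CH3, 4β-OSiEt3, C5=C6–OSiMe2Ph, C8(OSiMe3)=C9 | C[Si](C)(C)OC1=CC[C@@]2(C)CC[C@H](O[Si](CC)(CC)CC)C2=C(O[Si](C)(C)c2ccccc2)C1
F3 | step 11 | triisopropylsilyl enol ether analogue of 13 | C=C1[C@@H](O[Si](C)(C)C(C)(C)C)C[C@@]2(C)CC[C@H](O[Si](CC)(CC)CC)C2=C(O[Si](C(C)C)(C(C)C)C(C)C)C1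
F4 | step 11 | 4β-alcohol of F3 | C=C1[C@@H](O[Si](C)(C)C(C)(C)C)C[C@@]2(C)CC[C@H](O)C2=C(O[Si](C(C)C)(C(C)C)C(C)C)C1
F5 | step 11 | 4-oxo β-silyloxy enone | C=C1[C@@H](O[Si](C)(C)C(C)(C)C)C[C@@]2(C)CCC(=O)C2=C(O[Si](C(C)C)(C(C)C)C(C)C)C1
F6 | step 11 | 4β-hydroxy-4α-isopropyl silyl enol ether | C=C1[C@@H](O[Si](C)(C)C(C)(C)C)C[C@@]2(C)CC[C@@](O)(C(C)C)C2=C(O[Si](C(C)C)(C(C)C)C(C)C)C1
F7 | step 11 | hydroxy enone: 4β-OH, 4α-isopropyl, 5α-H, 6-oxo, C7=C8–CH3, 9α-OSiMe2t-Bu | O=C1C=C(C)[C@@H](O[Si](C)(C)C(C)(C)C)C[C@@]2(C)CC[C@@](O)(C(C)C)[C@H]12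
F8 | step 11 | diol: 4β-OH, 4α-isopropyl, 6α-OH, 9α-OSiMe2t-Bu | O[C@H]1C=C(C)[C@@H](O[Si](C)(C)C(C)(C)C)C[C@@]2(C)CC[C@@](O)(C(C)C)[C@H]12
F9 | step 13 | 4β-hydroxy-4α-(prop-1-en-2-yl) analogue of 22 | COc1cc(C(=O)O[C@H]2C=C(C)[C@@H](O[Si](C)(C)C(C)(C)C)C[C@@]3(C)CC[C@@](O)(C(C)=C)[C@H]23)ccc1O[Si](C)(C)C(C)(C)C
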